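**Plan**
- Cuts (side chain numbered from the ring CH2 as C1): the two quinone C=O groups go back to aryl methyl ethers. The chain is then cut at C17–C18 together with the C19–CH3 bond, giving a C33 aryl tetraprenyl homoallyl iodide, a C28 terminal alkyne and Me3Al.
- Enabling feature: C18=C19 is a trisubstituted alkene whose C19 methyl is cis to the C17 methylene. This is the pattern left by syn-methylmetalation of a terminal alkyne (C18≡C19) and a geometry-retaining coupling at C18. The benzoquinone ring is carried as the inert tetramethoxybenzene ring.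
- Ring half: aryl–C1 bond from an arylcopper and geranylgeranyl bromide; the terminal (E)-methyl is oxidised to the enal, methylenated, and the diene hydroborated to place iodine on C17.
- Tail half: farnesyl bromide plus a silylpropargyl anion (C18–C32), terminal allylic oxidation, then the C32–C33 bond by copper-catalysed coupling with the (R)-citronellyl Grignard reagent.
- Forward order: the halves are made in parallel, joined in a three-component union (alkyne + Me3Al + iodide), then oxidatively demethylated to the quinone.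
- Stereochemistry: five E alkenes are bought; C14=C15 and C30=C31 come from E-selective SeO2 oxidation; C18=C19 from syn carbometalation; C35 (S) comes unchanged from (R)-citronellyl bromide.

Key step: step 12

Remark: all-E geranylgeraniol (1), (2E,6E)-farnesyl bromide (13) and (R)-citronellyl bromide (19) are taken as purchasable; the stereocentre is R in 19 and S in the target only because the CIP ranking of its two chains changes, no bond to it being touched.

Step 1
Reactants: 1 (2E,6E,10E)-geranylgeraniol
Product: 2 (2E,6E,10E)-geranylgeranyl bromide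
Conditions: PBr3 (0.4 equiv), Et2O, −10 to 0 °C; used crude
Reagents that add atoms: phosphorus tribromide, BrP(Br)Br
Why: Bromination of a primary allylic alcohol with PBr3 at low temperature should proceed by SN2 without allylic shift or loss of the 2E geometry.

Step 2
Reactants: 3 1,2,3,4-tetramethoxy-5-methylbenzene; 2 (2E,6E,10E)-geranylgeranyl bromide
Product: 6 1-[(2E,6E,10E)-3,7,11,15-tetramethylhexadeca-2,6,10,14-tetraen-1-yl]-2,3,4,5-tetramethoxy-6-methylbenzene, via aryllithium 4 (not isolated), via arylcopper 5 (not isolated)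
Conditions: 3, n-BuLi, TMEDA, THF, 0 °C; CuBr·SMe2 (1 equiv), −40 °C; then 2, −40 °C to rt
Reagents that add atoms: none
Why: Directed ortho-lithiation at the only ring C–H (next to OMe), then copper-mediated allylic substitution at the primary carbon of 2 (SN2 mode), should give the aryl–C1 bond with the 2E alkene retained.

Step 3
Reactants: 6 geranylgeranyl arene
Product: 8 (2E,6E,10E,14E)-2,6,10,14-tetramethyl-16-(2,3,4,5-tetramethoxy-6-methylphenyl)hexadeca-2,6,10,14-tetraenal, via allylic alcohol 7 (not isolated)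
Conditions: SeO2 (0.3 equiv), t-BuOOH, salicylic acid (0.1 equiv), CH2Cl2, 0 °C to rt; filtration through silica; then MnO2, CH2Cl2, rt
Reagents that add atoms: selenium dioxide, O=[Se]=O; tert-butyl hydroperoxide, CC(C)(C)OO (the oxygen is delivered by SeO2 and replaced from t-BuOOH)
Why: Catalytic SeO2 allylic oxidation (ene reaction, then [2,3]-sigmatropic shift) should take the (E)-methyl group of the terminal, most accessible alkene, and MnO2 then carries the allylic alcohol on to the (E)-enal.

Step 4
Reactants: 8 (E)-enal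
Product: 9 1-[(2E,6E,10E,14E)-3,7,11,15-tetramethylheptadeca-2,6,10,14,16-pentaen-1-yl]-2,3,4,5-tetramethoxy-6-methylbenzene
Conditions: Ph3PCH3Br, KOt-Bu, THF, 0 °C to rt
Reagents that add atoms: methyltriphenylphosphonium bromide, C[P+](c1ccccc1)(c1ccccc1)c1ccccc1.[Br-]
Why: Wittig methylenation of the α-methyl enal adds C17 as a terminal vinyl group and leaves the C14=C15 geometry untouched.

Step 5
Reactants: 9 terminal 1,3-diene
Product: 11 (3E,7E,11E,15E)-3,7,11,15-tetramethyl-17-(2,3,4,5-tetramethoxy-6-methylphenyl)heptadeca-3,7,11,15-tetraen-1-ol, via B-alkyl-9-borabicyclononane 10 (not isolated)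
Conditions: 9-BBN (1.1 equiv), THF, 0 °C to rt; then NaOH, H2O2, 0 °C
Reagents that add atoms: hydrogen peroxide, OO (9-BBN, B1C2CCCC1CCC2, adds boron to intermediate 10 only)
Why: Hydroboration–oxidation: 9-BBN should add only to the monosubstituted terminal C=C of the diene, boron at the terminal carbon, because the trisubstituted alkenes react far more slowly, so that C17 becomes a CH2OH group.

Step 6
Reactants: 11 homoallylic alcohol
Product: 12 1-[(2E,6E,10E,14E)-17-iodo-3,7,11,15-tetramethylheptadeca-2,6,10,14-tetraen-1-yl]-2,3,4,5-tetramethoxy-6-methylbenzene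
Conditions: PPh3, imidazole, I2, CH2Cl2, 0 °C to rt
Reagents that add atoms: iodine, II
Why: Appel-type iodination of a primary alcohol through the alkoxyphosphonium salt, with SN2 displacement by iodide.

Step 7
Reactants: 13 (2E,6E)-farnesyl bromide; 14 1-(trimethylsilyl)propyne
Product: 16 trimethyl[(5E,9E)-6,10,14-trimethylpentadeca-5,9,13-trien-1-yn-1-yl]silane, via lithiated silylpropyne 15 (not isolated)
Conditions: 14, n-BuLi, THF, −78 to −20 °C; then 13, −78 °C to rt
Reagents that add atoms: none
Why: Propargylation of an allylic halide: the silyl group steers alkylation of the propargyl/allenyl anion to the propargylic carbon, and the primary allylic bromide reacts by SN2 with its E alkenes untouched.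

Step 8
Reactants: 16 silyl enyne
Product: 17 (2E,6E,10E)-2,6,10-trimethyl-15-(trimethylsilyl)pentadeca-2,6,10-trien-14-yn-1-ol
Conditions: SeO2 (0.3 equiv), t-BuOOH, salicylic acid (0.1 equiv), CH2Cl2, 0 °C to rt, conversion held back
Reagents that add atoms: selenium dioxide, O=[Se]=O; tert-butyl hydroperoxide, CC(C)(C)OO
Why: Catalytic SeO2 allylic oxidation should hydroxylate the (E)-methyl group of the terminal alkene, the most accessible of the three, and stop largely at the alcohol at partial conversion; the silylalkyne is inert.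

Step 9
Reactants: 17 allylic alcohol
Product: 18 [(5E,9E,13E)-15-bromo-6,10,14-trimethylpentadeca-5,9,13-trien-1-yn-1-yl]trimethylsilane
Conditions: CBr4, PPh3, CH2Cl2, −20 to 0 °C
Reagents that add atoms: carbon tetrabromide, BrC(Br)(Br)Br
Why: Appel bromination of a primary allylic alcohol proceeds by SN2 at low temperature without allylic transposition.

Step 10
Reactants: 19 (R)-citronellyl bromide; 18 allylic bromide
Product: 21 trimethyl[(5E,9E,13E,18S)-6,10,14,18,22-pentamethyltricosa-5,9,13,21-tetraen-1-yn-1-yl]silane, via citronellylmagnesium bromide 20 (not isolated)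
Conditions: 19, Mg, THF, rt to 40 °C; then added to 18, Li2CuCl4 (5 mol%), THF, −78 to 0 °C
Reagents that add atoms: none
Why: Copper-catalysed coupling of a primary alkyl Grignard reagent with a primary allylic bromide should occur at the CH2Br carbon with the E alkene retained; the stereocentre of 19 lies two carbons from the reacting centre and is not touched.

Step 11
Reactants: 21 silylalkyne
Product: 22 (5E,9E,13E,18S)-6,10,14,18,22-pentamethyltricosa-5,9,13,21-tetraen-1-yne
Conditions: K2CO3, MeOH/THF, rt
Reagents that add atoms: none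
Why: Base-catalysed methanolysis of the alkynyl C–Si bond frees the terminal alkyne.

Step 12
Reactants: 22 terminal alkyne (1.3 equiv); 12 homoallylic iodide
Product: 25 1-[(2E,6E,10E,14E,18E,22E,26E,30E,35S)-3,7,11,15,19,23,27,31,35,39-decamethyltetraconta-2,6,10,14,18,22,26,30,38-nonaen-1-yl]-2,3,4,5-tetramethoxy-6-methylbenzene, via alkenyldimethylalane 23 (not isolated), via alkenylzinc chloride 24 (not isolated)
Conditions: 22, Me3Al (2 equiv), Cp2ZrCl2 (0.25 equiv), ClCH2CH2Cl, 0 °C to rt; volatiles and excess Me3Al removed in vacuo; ZnCl2 (1.3 equiv), THF, 0 °C; then 12, Pd2(dba)3 (2 mol%), PCyp3 (8 mol%), N-methylimidazole, THF/NMP, 80 °C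
Reagents that add atoms: trimethylaluminium, C[Al](C)C
Why: Proposed new method: Cp2ZrCl2-catalysed methylalumination adds CH3 and AlMe2 syn across the C≡C of 22 (methyl to the internal carbon, aluminium to the terminal CH), ZnCl2 moves the alkenyl group to zinc, and zerovalent palladium carrying the bulky, electron-rich PCyp3 inserts into the primary C–I bond of 12 by an SN2-type oxidative addition, takes over the alkenyl group and eliminates the new CH2–CH= bond with retention of alkene geometry. The closest known reaction types are the one-pot carboalumination/cross-coupling of alkynes with aryl, alkenyl, allyl and benzyl halides under zinc co-catalysis and the Pd/trialkylphosphine Negishi coupling of alkenylzinc halides with unactivated primary alkyl iodides; their combination on a trisubstituted alkenylalane and a homoallylic iodide is not established. No ring is closed and no stereocentre is formed; the step creates C18=C19 as the E isomer because syn addition places the new methyl and the metal on the same side and both metal exchanges and the reductive elimination are stereoretentive. The selectivities needed are methyl delivery to the internal carbon (secured by the terminal alkyne and the zirconocene catalyst), transfer of the alkenyl and not a methyl group (secured by stripping excess Me3Al and the faster transmetalation of sp2 carbon), and coupling ahead of β-hydride elimination in the homoallylpalladium intermediate (secured by the phosphine/N-methylimidazole system). The eight existing alkenes, the aryl ethers and the remote stereocentre should be inert to these reagents.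

Step 13
Reactants: 25 tetramethoxyarene
Product: 26 2,3-dimethoxy-5-methyl-6-[(2E,6E,10E,14E,18E,22E,26E,30E,35S)-3,7,11,15,19,23,27,31,35,39-decamethyltetraconta-2,6,10,14,18,22,26,30,38-nonaen-1-yl]cyclohexa-2,5-diene-1,4-dione (target)
Conditions: (NH4)2Ce(NO3)6 (2.5 equiv), MeCN/CH2Cl2/H2O, 0 °C
Reagents that add atoms: water, O
Why: Oxidative demethylation of a hydroquinone dimethyl ether by tetravalent cerium: the electron-rich arene is oxidised in two one-electron steps, water adds at the two para methoxy-bearing carbons (those next to the methyl and the chain), two molecules of methanol leave and the 2,3-dimethoxy-1,4-benzoquinone remains, the isolated alkenes being much harder to oxidise.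

**Compound list**
1 | (2E,6E,10E)-geranylgeraniol | OC/C=C(\C)CC/C=C(\C)CC/C=C(\C)CCC=C(C)C | starting material
2 | (2E,6E,10E)-geranylgeranyl bromide | BrC/C=C(\C)CC/C=C(\C)CC/C=C(\C)CCC=C(C)C | intermediate
3 | 1,2,3,4-tetramethoxy-5-methylbenzene | COc1cc(C)c(OC)c(OC)c1OC | starting material
4 | (2,3,4,5-tetramethoxy-6-methylphenyl)lithium | [Li]c1c(C)c(OC)c(OC)c(OC)c1OC | intermediate
5 | (2,3,4,5-tetramethoxy-6-methylphenyl)copper | [Cu]c1c(C)c(OC)c(OC)c(OC)c1OC | intermediate
6 | 1-[(2E,6E,10E)-3,7,11,15-tetramethylhexadeca-2,6,10,14-tetraen-1-yl]-2,3,4,5-tetramethoxy-6-methylbenzene | COc1c(OC)c(OC)c(C/C=C(\C)CC/C=C(\C)CC/C=C(\C)CCC=C(C)C)c(C)c1OC | intermediate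
7 | (2E,6E,10E,14E)-2,6,10,14-tetramethyl-16-(2,3,4,5-tetramethoxy-6-methylphenyl)hexadeca-2,6,10,14-tetraen-1-ol | COc1c(OC)c(OC)c(C/C=C(\C)CC/C=C(\C)CC/C=C(\C)CC/C=C(\C)CO)c(C)c1OC | intermediate
8 | (2E,6E,10E,14E)-2,6,10,14-tetramethyl-16-(2,3,4,5-tetramethoxy-6-methylphenyl)hexadeca-2,6,10,14-tetraenal | COc1c(OC)c(OC)c(C/C=C(\C)CC/C=C(\C)CC/C=C(\C)CC/C=C(\C)C=O)c(C)c1OC | intermediate
9 | 1-[(2E,6E,10E,14E)-3,7,11,15-tetramethylheptadeca-2,6,10,14,16-pentaen-1-yl]-2,3,4,5-tetramethoxy-6-methylbenzene | COc1c(OC)c(OC)c(C/C=C(\C)CC/C=C(\C)CC/C=C(\C)CC/C=C(\C)C=C)c(C)c1OC | intermediate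
10 | 9-[(3E,7E,11E,15E)-3,7,11,15-tetramethyl-17-(2,3,4,5-tetramethoxy-6-methylphenyl)heptadeca-3,7,11,15-tetraen-1-yl]-9-borabicyclo[3.3.1]nonane | COc1c(OC)c(OC)c(C/C=C(\C)CC/C=C(\C)CC/C=C(\C)CC/C=C(\C)CCB2C3CCCC2CCC3)c(C)c1OC | intermediate
11 | (3E,7E,11E,15E)-3,7,11,15-tetramethyl-17-(2,3,4,5-tetramethoxy-6-methylphenyl)heptadeca-3,7,11,15-tetraen-1-ol | COc1c(OC)c(OC)c(C/C=C(\C)CC/C=C(\C)CC/C=C(\C)CC/C=C(\C)CCO)c(C)c1OC | intermediate
12 | 1-[(2E,6E,10E,14E)-17-iodo-3,7,11,15-tetramethylheptadeca-2,6,10,14-tetraen-1-yl]-2,3,4,5-tetramethoxy-6-methylbenzene | COc1c(OC)c(OC)c(C/C=C(\C)CC/C=C(\C)CC/C=C(\C)CC/C=C(\C)CCI)c(C)c1OC | intermediate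
13 | (2E,6E)-farnesyl bromide | BrC/C=C(\C)CC/C=C(\C)CCC=C(C)C | starting material
14 | 1-(trimethylsilyl)propyne | CC#C[Si](C)(C)C | starting material
15 | [3-(trimethylsilyl)prop-2-yn-1-yl]lithium | [Li]CC#C[Si](C)(C)C | intermediate
16 | trimethyl[(5E,9E)-6,10,14-trimethylpentadeca-5,9,13-trien-1-yn-1-yl]silane | C[Si](C)(C)C#CCC/C=C(\C)CC/C=C(\C)CCC=C(C)C | intermediate
17 | (2E,6E,10E)-2,6,10-trimethyl-15-(trimethylsilyl)pentadeca-2,6,10-trien-14-yn-1-ol | C[Si](C)(C)C#CCC/C=C(\C)CC/C=C(\C)CC/C=C(\C)CO | intermediate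
18 | [(5E,9E,13E)-15-bromo-6,10,14-trimethylpentadeca-5,9,13-trien-1-yn-1-yl]trimethylsilane | C[Si](C)(C)C#CCC/C=C(\C)CC/C=C(\C)CC/C=C(\C)CBr | intermediate
19 | (R)-citronellyl bromide, (6R)-8-bromo-2,6-dimethyloct-2-ene | BrCC[C@H](C)CCC=C(C)C | starting material
20 | [(3R)-3,7-dimethyloct-6-en-1-yl]magnesium bromide | Br[Mg]CC[C@H](C)CCC=C(C)C | intermediate
21 | trimethyl[(5E,9E,13E,18S)-6,10,14,18,22-pentamethyltricosa-5,9,13,21-tetraen-1-yn-1-yl]silane | C[Si](C)(C)C#CCC/C=C(\C)CC/C=C(\C)CC/C=C(\C)CCC[C@H](C)CCC=C(C)C | intermediate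
22 | (5E,9E,13E,18S)-6,10,14,18,22-pentamethyltricosa-5,9,13,21-tetraen-1-yne | C#CCC/C=C(\C)CC/C=C(\C)CC/C=C(\C)CCC[C@H](C)CCC=C(C)C | intermediate
23 | dimethyl[(1E,5E,9E,13E,18S)-2,6,10,14,18,22-hexamethyltricosa-1,5,9,13,21-pentaen-1-yl]alumane | C[Al](C)/C=C(\C)CC/C=C(\C)CC/C=C(\C)CC/C=C(\C)CCC[C@H](C)CCC=C(C)C | intermediate
24 | chloro[(1E,5E,9E,13E,18S)-2,6,10,14,18,22-hexamethyltricosa-1,5,9,13,21-pentaen-1-yl]zinc | Cl[Zn]/C=C(\C)CC/C=C(\C)CC/C=C(\C)CC/C=C(\C)CCC[C@H](C)CCC=C(C)C | intermediate
25 | 1-[(2E,6E,10E,14E,18E,22E,26E,30E,35S)-3,7,11,15,19,23,27,31,35,39-decamethyltetraconta-2,6,10,14,18,22,26,30,38-nonaen-1-yl]-2,3,4,5-tetramethoxy-6-methylbenzene | COc1c(OC)c(OC)c(C/C=C(\C)CC/C=C(\C)CC/C=C(\C)CC/C=C(\C)CC/C=C(\C)CC/C=C(\C)CC/C=C(\C)CC/C=C(\C)CCC[C@H](C)CCC=C(C)C)c(C)c1OC | intermediate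
26 | 2,3-dimethoxy-5-methyl-6-[(2E,6E,10E,14E,18E,22E,26E,30E,35S)-3,7,11,15,19,23,27,31,35,39-decamethyltetraconta-2,6,10,14,18,22,26,30,38-nonaen-1-yl]cyclohexa-2,5-diene-1,4-dione | COC1=C(OC)C(=O)C(C/C=C(\C)CC/C=C(\C)CC/C=C(\C)CC/C=C(\C)CC/C=C(\C)CC/C=C(\C)CC/C=C(\C)CC/C=C(\C)CCC[C@H](C)CCC=C(C)C)=C(C)C1=O | target

**Count and risks**

Total step count: 13. Longest linear sequence: 8 steps (steps 1–6, 12, 13); the tail branch is steps 7–11.

Steps most likely to fail:

Step 12. The alkylpalladium intermediate may undergo β-hydride elimination before transmetalation, a methyl group may be transferred in place of the alkenyl group, or the exchange from aluminium to zinc may be too slow. Fallback with reversed polarity, from 22 and 12, returning at 25: the carboalumination mixture from 22 (alane 23) is quenched with I2 in THF at −30 °C to give the (E)-alkenyl iodide F1. Iodide 12 is treated with t-BuLi (2 equiv, Et2O, −78 °C) to give the homoallyllithium F2 and then with ZnBr2 (THF) to give the homoallylzinc bromide F3. F1 and F3 are joined with Pd(PPh3)4 (cat.) in THF at rt, a Negishi alkenyl–homoallyl coupling (alkenyl halide with an alkylzinc reagent), to give 25.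

Step 3. The oxidation may lose site selectivity among the four trisubstituted alkenes, over-oxidise, or attack the electron-rich arene and its doubly activated benzylic CH2. Fallback from 17 and 3, returning at 7, which MnO2 then takes to 8 as in the second half of step 3. The allylic oxidation is left on the smaller, arene-free chain (step 8) and the aryl–chain junction is made by carbometalation. Compound 17 is desilylated (K2CO3, MeOH) to the alkynol F4. Compound 3 is chloromethylated (paraformaldehyde, HCl, Blanc reaction) to the benzylic chloride F5. F4 with Me3Al (3 equiv, the first consumed by the OH group) and Cp2ZrCl2 (cat.) in ClCH2CH2Cl gives the alkenylalane F6. F6 is coupled with F5 under zerovalent nickel (from NiCl2(PPh3)2 and n-BuLi, cat.) in THF at rt, a coupling type known for alkenylalanes and benzylic chlorides; aqueous work-up gives 7.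

Step 10. The Grignard reagent may attack with allylic transposition, the C30=C31 geometry may erode, or the reagent may homocouple. Fallback from 19 and 18, returning at 21. Compound 19 and PhSO2Na (DMF, 60 °C) give the (R)-citronellyl phenyl sulfone F7. n-BuLi (THF, −78 °C) gives the α-sulfonyl carbanion F8, a soft stabilised nucleophile that should alkylate 18 cleanly at the primary carbon to give the sulfone F9 (epimers at the sulfonyl carbon, of no consequence). Reductive desulfonylation with Na(Hg), Na2HPO4, MeOH/THF, −20 °C gives 21.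

**Further compounds**
F1 | step 12 | (1E,5E,9E,13E,18S)-1-iodo-2,6,10,14,18,22-hexamethyltricosa-1,5,9,13,21-pentaene | I/C=C(\C)CC/C=C(\C)CC/C=C(\C)CC/C=C(\C)CCC[C@H](C)CCC=C(C)C
F2 | step 12 | [(3E,7E,11E,15E)-3,7,11,15-tetramethyl-17-(2,3,4,5-tetramethoxy-6-methylphenyl)heptadeca-3,7,11,15-tetraen-1-yl]lithium | COc1c(OC)c(OC)c(C/C=C(\C)CC/C=C(\C)CC/C=C(\C)CC/C=C(\C)CC[Li])c(C)c1OC
F3 | step 12 | bromo[(3E,7E,11E,15E)-3,7,11,15-tetramethyl-17-(2,3,4,5-tetramethoxy-6-methylphenyl)heptadeca-3,7,11,15-tetraen-1-yl]zinc | COc1c(OC)c(OC)c(C/C=C(\C)CC/C=C(\C)CC/C=C(\C)CC/C=C(\C)CC[Zn]Br)c(C)c1OC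
F4 | step 3 | (2E,6E,10E)-2,6,10-trimethylpentadeca-2,6,10-trien-14-yn-1-ol | C#CCC/C=C(\C)CC/C=C(\C)CC/C=C(\C)CO
F5 | step 3 | 1-(chloromethyl)-2,3,4,5-tetramethoxy-6-methylbenzene | ClCc1c(C)c(OC)c(OC)c(OC)c1OC
F6 | step 3 | (1E,5E,9E,13E)-1-(dimethylalumanyl)-2,6,10,14-tetramethylpentadeca-1,5,9,13-tetraen-15-ol dimethylaluminium alkoxide | C[Al](C)/C=C(\C)CC/C=C(\C)CC/C=C(\C)CC/C=C(\C)CO[Al](C)C
F7 | step 10 | {[(3R)-3,7-dimethyloct-6-en-1-yl]sulfonyl}benzene | O=S(=O)(CC[C@H](C)CCC=C(C)C)c1ccccc1
F8 | step 10 | [(3R)-3,7-dimethyl-1-(phenylsulfonyl)oct-6-en-1-yl]lithium | [Li]C(C[C@H](C)CCC=C(C)C)S(=O)(=O)c1ccccc1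
F9 | step 10 | trimethyl[(5E,9E,13E,18R)-6,10,14,18,22-pentamethyl-16-(phenylsulfonyl)tricosa-5,9,13,21-tetraen-1-yn-1-yl]silane, sulfonyl carbon unassigned | C[Si](C)(C)C#CCC/C=C(\C)CC/C=C(\C)CC/C=C(\C)CC(C[C@H](C)CCC=C(C)C)S(=O)(=O)c1ccccc1
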